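In the amber run E climbs by 18 percentage points between 4.00 h and 20.0 h, while G moves by 1.1 points. So I suspect that G and Z keep a balance while the later steps creep.

| flask | G | Q | D | remark | time |
|---|---|---|---|---|---|
| ochre | 0.10 M | 0.095 M | 0.20 M | run made earlier |  |
| amber | 0.10 M | 0.23 M | 0.20 M | run made earlier |  |
| ash | 0.10 M | 0.0700 M | 0.200 M |  | 30 h |
| elm | 0.10 M | 0.180 M | 0.200 M |  | 30 h |

| run | time / h | J / % | E / % | Z / % | G / % |
|---|---|---|---|---|---|
| ochre | 1.33 | 4.0 | 0.6 | 37.4 | 56.4 |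
| ochre | 4.00 | 6.4 | 2.3 | 43.5 | 45.3 |
| ochre | 8.00 | 5.7 | 3.2 | 41.5 | 43.9 |
| ochre | 12.0 | 6.4 | 4.4 | 39.6 | 44.0 |
| ochre | 15.0 | 5.6 | 5.2 | 38.1 | 42.7 |
| ochre | 20.0 | 5.7 | 6.0 | 36.8 | 42.6 |
| amber | 4.00 | 17.6 | 15.5 | 46.8 | 19.2 |
| amber | 8.00 | 13.1 | 24.9 | 40.0 | 19.1 |
| amber | 10.0 | 12.4 | 28.0 | 37.9 | 19.6 |
| amber | 15.0 | 10.7 | 31.0 | 35.4 | 20.2 |
| amber | 20.0 | 10.4 | 33.2 | 34.1 | 20.3 |

(scatter of a reading: 0.3 percentage points)

- which of these there is most of at the end, counted by the G in it, ash (J / E / Z / G)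
- which of these there is most of at the end, counted by the G in it, elm (J / E / Z / G)
- amount of the one of these that there is most of at the end, in percent of the G charged, ash
- amount of the one of these that there is most of at the end, in percent of the G charged, elm



I take each exchange to swap one Q for one D, so the readings give cQ and cD. My quantity is the split constant K = cZ·cD/(cG·cQ), an equilibrium constant.

cQ = charged Q − charged G × (Z + 2J + 3E)

ochre, 20.0 h: cQ = 0.0288 M, K = 7.98

amber, 20.0 h: cQ = 0.0755 M, K = 7.89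

The two runs agree, so I read K = 7.94, and cZ/cG = K·cQ/cD.

If ash ran the first exchange by itself, cZ would be 0.0449 M, and cZ/cG 0.814. But J and E spend Q too, 0.0294 M of it in ochre. The earlier runs kept a similar part of their Q, on average 31.6%, so I use that:

ash: cZ/cG = 0.707

elm: cZ/cG = 1.40

So I expect G to exceed Z in ash, and Z to exceed G in elm.

Another doubt: the percentages don't close. Ochre lacks 8.90% and amber 2.00%, a ratio of 4.45 against 4.40 for the square of G. Yet K held across both. Scaling ochre's gap to 30 h gives 13.3% lost in ash. With ochre's J and E as an allowance, my estimate of G in ash is 43.9%.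

The forecast says G at 47% for ash and Z at 35% for elm, and calls the gap “probably a slow G side-drain”. Its G for ash is higher than my estimate.

The flasks give G at 44.6% in ash and Z at 35.9% in elm.

    J + Q ⇌ D + E (K = 17.0, k = 2.30 M⁻¹ h⁻¹)
    G + Q ⇌ D + Z (K = 7.80, k = 7.70 M⁻¹ h⁻¹)
    2 G → X (k = 0.110 M⁻¹ h⁻¹)
    Z + Q ⇌ D + J (K = 1.40, k = 3.10 M⁻¹ h⁻¹)

Ash ends with K·cQ/cD = 0.685 from its Q and D, and its Z and G stand at 0.685. A neighbouring flask is ash with 0.025 M of G charged instead. At its end it keeps 58% of its Q and holds 115% of its D charge, so there K·cQ/cD = 1.40. In that flask Z leads at the end, with Z at 39.7% against G at 28.9%.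

Readings and results were generated by integration with made-up constants, and the scatter is random.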